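(All runs were computed with made-up constants.)

In a one-step world your flask would hold one product and there would be nothing to watch. Here the captured material splits between target and other capture product, so measure that split from its even point.

all flasks: starting material 0.020 M; gas 1.2 mM (held)
- spring: second nucleophile 0.040 M; run made earlier
- flask: second nucleophile 0.0800 M; time 12 h

spring run (percent of the starting material charged)

| time / min | target / % | other capture product / % |
|---|---|---|
| 4.00 | 2.4 | 0.9 |
| 12.0 | 5.3 | 3.2 |
| 20.0 | 10.9 | 6.0 |
| 30.0 | 12.9 | 6.9 |
| 40.0 | 14.2 | 5.3 |
| 60.0 | 16.3 | 7.0 |
| 80.0 | 15.7 | 8.4 |

(readings scatter by 1 percentage point)

- share of target in target plus other capture product at 6.0 min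
- share of target in target plus other capture product at 12 h
- which of target and other capture product there is more of at 12 h

- at the start none of the gas is in solution

You take over starting material, second nucleophile and held gas, with none of the gas dissolved at the start. The spring readings from 40.0 min on give 2.23 for target over other capture product, and this ratio is the capture odds, with the even split at one. My assumption, which these runs do not test, is that dissolved gas makes the target and second nucleophile makes the other capture product, so with the gas held the odds fall as that charge rises. This flask has twice the spring charge, so at 12 h I expect odds of 1.12 and a target share of 52.8%, with more target than other capture product. At 6.0 min I expect a lower share, a judgement that the scattered early spring readings do not test. On my assumption the odds rest on both the gas hold and the second nucleophile charge, so leave both alone.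

The forecast, reading “the second nucleophile making the target while the dissolved gas makes the other capture product”, gives 82% and 80%, with target ahead; my late share differs from its figure.

The flask gives 45.4% at 6.0 min and 56.1% at 12 h, with target ahead.

    starting material → intermediate (k = 0.0900 min⁻¹)
    first nucleophile + intermediate → target (k = 150 M⁻¹ min⁻¹)
    second nucleophile + intermediate → other capture product (k = 0.760 M⁻¹ min⁻¹)
    intermediate → solvolysis product (k = 0.350 min⁻¹)
    intermediate → side product (k = 0.00600 min⁻¹)
    gas ⇌ first nucleophile, rate k6*(csat - [first nucleophile]) (kL = 0.190 min⁻¹)
    2 first nucleophile → homo dimer (k = 1.10 M⁻¹ min⁻¹)

The flask's 15.5% and 12.2% make odds of 1.27, against my 1.12. In this flask, intermediate goes to solvolysis product at 0.35 min⁻¹, which is faster than its capture by first nucleophile at saturation, 0.180 min⁻¹, or by second nucleophile at its charge, 0.0608 min⁻¹, and solvolysis product stands at 71.1% after 12.0 h.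

With 0.048 M of second nucleophile, the neighbour's odds reckon to 1.86, a share of 65.0%. The computed share in that neighbour at 12 h is 67.7%.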